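## Retrosynthetic overview

- The target is reached by global MOM removal from a bis-MOM isoflavan; the pyran ring (ring C) is closed just before that by Mitsunobu etherification (O1–C2) of a phenol/primary alcohol.
- Key disconnection C3–C1': the α-carbon of a ring-A lactol (a masked 3-arylpropanal, used as its chiral enamine) is arylated by ring B delivered as an aryl cation equivalent (an aryl(mesityl)iodonium salt, CuBr/chiral imidazolidinone). The innately nucleophilic ring-B carbon therefore reacts with inverted polarity, and this single step sets C3 as (R).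
- The lactol comes from a dihydrocoumarin made from 5-methoxyresorcinol and acrylic acid. Ring C is thus first formed as a lactone, opened reductively after the key step, and re-closed last.
- The iodonium salt comes from an arylstannane made by two successive directed ortho-lithiations of 3-methoxyphenol MOM ether (prenyl first, then tin); rings A and B are bought as benzenes.

Assumption: [hydroxy(tosyloxy)iodo]mesitylene is taken as a bought reagent (otherwise one operation from iodomesitylene diacetate and TsOH·H2O, not counted).

## Route

Step 1
Reactants: 1 5-methoxybenzene-1,3-diol; 2 acrylic acid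
Product: 3 7-hydroxy-5-methoxychroman-2-one
Conditions: Amberlyst-15, toluene, reflux (Dean–Stark), slight excess of 1
Reagents that add atoms: none
Why: Acid-catalysed Friedel–Crafts hydroarylation of acrylic acid followed by lactonisation gives the dihydrocoumarin in one operation; C–C bond formation is expected mainly at C4 of 1 (para to one OH, and two such sites against one C2 site), as in formylation and acylation of orcinol-type resorcinols, and the minor 5-hydroxy-7-methoxy isomer is removed by chromatography.

Step 2
Reactants: 3 7-hydroxy-5-methoxychroman-2-one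
Product: 4 5-methoxy-7-(methoxymethoxy)chroman-2-one
Conditions: MOMCl, i-Pr2NEt, CH2Cl2, 0 °C → rt
Reagents that add atoms: chloromethyl methyl ether (MOMCl), COCCl
Why: O-alkylation of the only free phenol (MOM protection) under a non-nucleophilic amine base that leaves the aryl lactone closed.

Step 3
Reactants: 4 5-methoxy-7-(methoxymethoxy)chroman-2-one
Product: 5 5-methoxy-7-(methoxymethoxy)chroman-2-ol
Conditions: i-Bu2AlH (1.1 equiv), CH2Cl2, −78 °C
Reagents that add atoms: none
Why: Partial hydride reduction of a lactone at −78 °C stops at the aluminium hemiacetal, which gives the lactol (a masked 3-arylpropanal) on hydrolysis.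

Step 4
Reactants: 6 3-methoxyphenol
Product: 7 1-methoxy-3-(methoxymethoxy)benzene
Conditions: MOMCl, i-Pr2NEt, CH2Cl2, 0 °C → rt
Reagents that add atoms: chloromethyl methyl ether (MOMCl), COCCl
Why: O-alkylation (MOM protection) turns the phenol into a chelating directing group for the two ortho-lithiations that follow.

Step 5
Reactants: 7 1-methoxy-3-(methoxymethoxy)benzene
Product: 9 1-methoxy-3-(methoxymethoxy)-2-(3-methylbut-2-en-1-yl)benzene, via aryllithium 8 (not isolated)
Conditions: n-BuLi (1.1 equiv), THF, 0 °C → rt; then CuI (10 mol%), prenyl bromide, −78 °C → rt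
Reagents that add atoms: prenyl bromide (1-bromo-3-methylbut-2-ene), CC(C)=CCBr; n-BuLi, [Li]CCCC (supplies the lithium of 8)
Why: Directed ortho-metalation occurs at the carbon flanked by OMe and OMOM (cooperative direction), and copper-catalysed SN2 allylation at the primary carbon of prenyl bromide gives the linear prenyl arene.

Step 6
Reactants: 9 1-methoxy-3-(methoxymethoxy)-2-(3-methylbut-2-en-1-yl)benzene
Product: 11 tributyl[4-methoxy-2-(methoxymethoxy)-3-(3-methylbut-2-en-1-yl)phenyl]stannane, via aryllithium 10 (not isolated)
Conditions: n-BuLi (1.2 equiv), TMEDA, Et2O, 0 °C; then Bu3SnCl, −78 °C → rt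
Reagents that add atoms: tributyltin chloride, CCCC[Sn](Cl)(CCCC)CCCC; n-BuLi, [Li]CCCC (supplies the lithium of 10)
Why: A second directed ortho-metalation takes place next to the stronger chelating OMOM director (kinetic ring lithiation in ether/TMEDA) and the aryllithium is trapped by the tin electrophile, fixing the future C1' position.

Step 7
Reactants: 11 tributyl[4-methoxy-2-(methoxymethoxy)-3-(3-methylbut-2-en-1-yl)phenyl]stannane
Product: 13 [4-methoxy-2-(methoxymethoxy)-3-(3-methylbut-2-en-1-yl)phenyl](2,4,6-trimethylphenyl)iodonium trifluoromethanesulfonate, via iodonium tosylate 12 (not isolated)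
Conditions: MesI(OH)OTs (1.0 equiv), CH2Cl2, 0 °C → rt; then stir with aq. NaOTf (5 equiv), precipitate from Et2O
Reagents that add atoms: [hydroxy(tosyloxy)iodo]mesitylene, Cc1cc(C)c(c(C)c1)I(O)OS(=O)(=O)c1ccc(C)cc1; NaOTf, [Na+].[O-]S(=O)(=O)C(F)(F)F
Why: Ipso-substitution of the C–Sn bond by the electrophilic trivalent iodine centre (iododestannylation) is regiospecific and runs without added acid, so the MOM ether and the prenyl group survive, and anion metathesis gives the weakly coordinating triflate.

Step 8
Reactants: 5 5-methoxy-7-(methoxymethoxy)chroman-2-ol (1.5 equiv); 13 the aryl(mesityl)iodonium triflate (1.0 equiv)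
Product: 15 2-{(2R)-3-hydroxy-2-[4-methoxy-2-(methoxymethoxy)-3-(3-methylbut-2-en-1-yl)phenyl]propyl}-3-methoxy-5-(methoxymethoxy)phenol, via arylated lactol 14 (not isolated)
Conditions: CuBr (10 mol%), (2S,5S)-5-benzyl-2-tert-butyl-3-methylimidazolidin-4-one·CCl3CO2H (20 mol%), NaHCO3 (1.5 equiv), toluene/Et2O 2:1, 23 °C; then MeOH, NaBH4, 0 °C
Reagents that add atoms: none
Why: Proposed new method: the closest known reaction is the copper/imidazolidinone-catalysed enantioselective α-arylation of aldehydes with diaryliodonium salts, here extended to a lactol donor and an ortho-alkoxy aryl group; lactol 5 opens to its hydroxy-aldehyde and condenses with the amine to an E-enamine turned away from the tert-butyl group, CuBr and 13 give an electrophilic aryl–copper species (trivalent copper) carrying the less hindered non-mesityl aryl, this aryl is delivered to the enamine face not blocked by the benzyl group (Si face, giving R at C3), the product re-closes to lactol 14, which shelters the new α-aryl centre from enolisation, and NaBH4 reduces 14 through its open form to diol 15.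

Step 9
Reactants: 15 the (R)-phenol-diol
Product: 16 (3R)-5-methoxy-7-(methoxymethoxy)-3-[4-methoxy-2-(methoxymethoxy)-3-(3-methylbut-2-en-1-yl)phenyl]chroman
Conditions: PPh3, DIAD, THF (0.02 M), 0 °C → rt
Reagents that add atoms: none
Why: Mitsunobu etherification closes the six-membered ring between the only free phenol and the activated primary alcohol; the C3 centre is one carbon away from the reacting carbon and is untouched, and the ring-B oxygen is blocked as its MOM ether so no dihydrobenzofuran can form.

Step 10
Reactants: 16 the bis-MOM isoflavan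
Product: 17 (3R)-3-[2-hydroxy-4-methoxy-3-(3-methylbut-2-en-1-yl)phenyl]-5-methoxychroman-7-ol
Conditions: 3 M aq. HCl, MeOH, 40 °C, monitored and stopped at full conversion
Reagents that add atoms: none
Why: Acid-catalysed acetal cleavage removes both MOM groups, with methanol trapping the methoxymethyl cation as dimethoxymethane, under conditions mild enough that the ortho-prenyl phenol does not cyclise to a dimethylchroman and C3 is not affected.

## Compound list

1 | 5-methoxybenzene-1,3-diol (5-methoxyresorcinol) | COc1cc(O)cc(O)c1 | starting material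
2 | acrylic acid | C=CC(=O)O | starting material
3 | 7-hydroxy-5-methoxychroman-2-one | COc1cc(O)cc2c1CCC(=O)O2 | intermediate
4 | 5-methoxy-7-(methoxymethoxy)chroman-2-one | COc1cc(OCOC)cc2c1CCC(=O)O2 | intermediate
5 | 5-methoxy-7-(methoxymethoxy)chroman-2-ol (C2 unassigned; in equilibrium with the open hydroxy-aldehyde) | COc1cc(OCOC)cc2c1CCC(O)O2 | intermediate
6 | 3-methoxyphenol | COc1cccc(O)c1 | starting material
7 | 1-methoxy-3-(methoxymethoxy)benzene | COCOc1cccc(OC)c1 | intermediate
8 | [2-methoxy-6-(methoxymethoxy)phenyl]lithium | [Li]c1c(OC)cccc1OCOC | intermediate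
9 | 1-methoxy-3-(methoxymethoxy)-2-(3-methylbut-2-en-1-yl)benzene | COCOc1cccc(OC)c1CC=C(C)C | intermediate
10 | [4-methoxy-2-(methoxymethoxy)-3-(3-methylbut-2-en-1-yl)phenyl]lithium | [Li]c1ccc(OC)c(CC=C(C)C)c1OCOC | intermediate
11 | tributyl[4-methoxy-2-(methoxymethoxy)-3-(3-methylbut-2-en-1-yl)phenyl]stannane | CCCC[Sn](CCCC)(CCCC)c1ccc(OC)c(CC=C(C)C)c1OCOC | intermediate
12 | [4-methoxy-2-(methoxymethoxy)-3-(3-methylbut-2-en-1-yl)phenyl](2,4,6-trimethylphenyl)iodonium 4-methylbenzenesulfonate | COCOc1c([I+]c2c(C)cc(C)cc2C)ccc(OC)c1CC=C(C)C.Cc1ccc(S(=O)(=O)[O-])cc1 | intermediate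
13 | [4-methoxy-2-(methoxymethoxy)-3-(3-methylbut-2-en-1-yl)phenyl](2,4,6-trimethylphenyl)iodonium trifluoromethanesulfonate | COCOc1c([I+]c2c(C)cc(C)cc2C)ccc(OC)c1CC=C(C)C.[O-]S(=O)(=O)C(F)(F)F | intermediate
14 | (3R)-5-methoxy-7-(methoxymethoxy)-3-[4-methoxy-2-(methoxymethoxy)-3-(3-methylbut-2-en-1-yl)phenyl]chroman-2-ol (C2 epimer mixture) | COc1cc(OCOC)cc2c1C[C@H](c1ccc(OC)c(CC=C(C)C)c1OCOC)C(O)O2 | intermediate
15 | 2-{(2R)-3-hydroxy-2-[4-methoxy-2-(methoxymethoxy)-3-(3-methylbut-2-en-1-yl)phenyl]propyl}-3-methoxy-5-(methoxymethoxy)phenol | COCOc1cc(O)c(C[C@H](c2ccc(OC)c(CC=C(C)C)c2OCOC)CO)c(OC)c1 | intermediate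
16 | (3R)-5-methoxy-7-(methoxymethoxy)-3-[4-methoxy-2-(methoxymethoxy)-3-(3-methylbut-2-en-1-yl)phenyl]chroman | COc1cc(OCOC)cc2c1C[C@H](c1ccc(OC)c(CC=C(C)C)c1OCOC)CO2 | intermediate
17 | (3R)-3-[2-hydroxy-4-methoxy-3-(3-methylbut-2-en-1-yl)phenyl]-5-methoxychroman-7-ol | COc1cc(O)cc2c1C[C@H](c1ccc(OC)c(CC=C(C)C)c1O)CO2 | target

## Step count and risks

Total step count: 10 (steps 1–3 for the ring-A lactol, steps 4–7 for the iodonium salt, steps 8–10 after convergence).
Longest linear sequence: 7 steps (steps 4, 5, 6, 7, 8, 9, 10).

The three steps most likely to fail: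

Step 8 (key arylation). The ortho-alkoxy aryl group may transfer slowly, the lactol may form its enamine reluctantly, and ring A or the open-form phenol may be arylated. The sense of induction is predicted from the enamine model only and must be checked by the sign of rotation against known (R)-isoflavans; the (2R,5R) catalyst is the remedy if it is opposite. The fallback sets out from lactone 4 (with 13) and comes back at diol 15. Lactone 4 is converted with LiN(SiMe3)2 and Me3SiCl (THF, −78 °C) into the silyl ketene acetal 5-methoxy-7-(methoxymethoxy)-2-(trimethylsilyloxy)-4H-chromene F1. F1 is arylated by 13 under (CuOTf)2·C6H6 (monovalent copper) and a phenyl-substituted bis(oxazoline) ligand in CH2Cl2, the ligand antipode being chosen to give (3R)-5-methoxy-7-(methoxymethoxy)-3-[4-methoxy-2-(methoxymethoxy)-3-(3-methylbut-2-en-1-yl)phenyl]chroman-2-one F2. F2 is reduced with LiBH4 (THF, 0 °C) to 15. This replaces the catalytic chiral enamine by a preformed enolate equivalent, moves the asymmetric induction onto the metal–ligand complex, and keeps every phenol masked during the C–C bond formation.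

Step 6 (second lithiation). The benzylic–allylic CH2 of the prenyl group may be deprotonated in place of the ring position. The fallback sets out from 9 and comes back at 13. Compound 9 is treated directly with MesI(OH)OTs in CF3CH2OH at 0 °C, so that the trivalent iodine electrophile substitutes the ring C–H para to the methoxy group without any strong base, followed by the same NaOTf exchange through 12. The regioselectivity over the position para to OMOM would have to be verified, and this fallback makes no compound outside the list (F0).

Step 1 (regiochemistry of the annulation). Attack at C2 of 1 would give the 5-hydroxy-7-methoxy isomer. The fallback sets out from 1 and comes back at 3. Vilsmeier–Haack formylation of 1 (POCl3, DMF, then aq. NaOAc) gives crystalline 2,4-dihydroxy-6-methoxybenzaldehyde F3, whose substitution pattern is easily proven (one chelated OH). F3 is then heated with Meldrum's acid in HCO2H/Et3N (reductive Knoevenagel condensation, lactonisation with loss of acetone, decarboxylation) to give 3 with the C4 carbon placed unambiguously.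

Further compounds
F1 | step 8 | 5-methoxy-7-(methoxymethoxy)-2-(trimethylsilyloxy)-4H-chromene | COc1cc(OCOC)cc2c1CC=C(O[Si](C)(C)C)O2
F2 | step 8 | (3R)-5-methoxy-7-(methoxymethoxy)-3-[4-methoxy-2-(methoxymethoxy)-3-(3-methylbut-2-en-1-yl)phenyl]chroman-2-one | COc1cc(OCOC)cc2c1C[C@H](c1ccc(OC)c(CC=C(C)C)c1OCOC)C(=O)O2
F0 | step 6 | none | none
F3 | step 1 | 2,4-dihydroxy-6-methoxybenzaldehyde | COc1cc(O)cc(O)c1C=O
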